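Convention used throughout: positions are numbered as in the azulene skeleton of the target (C1 and C2 methylenes, C3 carbinol, C3a ring-fusion CH, C4 ester carbon, C5, C6 methyl-bearing alkene carbon, C7, C8, C8a angular-methyl carbon). β is the face of the angular methyl, and in this numbering the target is (3R,3aS,4S,8aR).

## The problem

The target 19 is a trans-fused hydroazulene, a cyclopentane fused to a cycloheptene, with four stereocentres: the all-carbon quaternary C8a (methyl), C3a (H), the tertiary carbinol C3 (isopropyl) and the acylated secondary carbinol C4. Three of them are contiguous along C3–C3a–C4, and no chiral-pool fragment maps onto the quaternary centre, so absolute configuration has to come from a reagent. Once C8a is fixed it can control the rest: a C3 enolate is protonated at C3a anti to the angular methyl (trans fusion), a nucleophile enters the C3 ketone anti to that methyl, and the resulting 3β-hydroxyl can deliver oxygen to C4. The C4 oxygen must end on the α face, opposite the tertiary hydroxyl, while C5 stays a methylene and the trisubstituted C6=C7 alkene stays where it is. Fragile features are the tertiary alcohol 1,3 to the ester (dehydration, retro-aldol at the ketone level), the homoallylic ester (elimination to a diene), the phenolic ester, and the β,γ-unsaturated ketones on the way, whose alkenes slide into conjugation with base. The enabling feature is the seven-membered ring C3a–C4–C5–C6–C7–C8–C8a with its methyl on C6: it is a p-tolyl ring (C8a ipso, C4 and C8 ortho, C6 para) into which one carbon, C3a, has been inserted. C3a carries the C3 oxygen, and the C1–C2 chain ties C3 back to C8a, which is what a diazomethyl ketone on a two-methylene tether to a p-tolyl ring delivers in a Buchner reaction.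

## Retrosynthesis

**Ester C4–O bond.** Target 19 is cut to diol 17 and salicylic acid 18. The hydroxyl-directed chemistry used below places the C4 oxygen on the β face, so esterification with inversion (Mitsunobu) is chosen over a retentive acylation. It corrects C4 and installs the salicylate in one operation, and the unprotected phenol can be carried because the carboxyl is far more acidic. The forward step must displace at a hindered secondary centre without eliminating toward C5.

**C4–O and C5–H.** Diol 17 comes from vinyl epoxide 16, and 16 from dienol 15. Hydroboration of the diene in 15 was the neighbouring option, but its regio- and chemoselectivity between C4=C5 and the more electron-rich C6=C7 are not predictable. The tertiary 3β-hydroxyl, in contrast, is homoallylic only to C4=C5 and can direct an epoxidation there. Formate hydrogenolysis of the alkenyl oxirane then puts hydrogen on C5 and keeps C6=C7. Compound 15 has one stereocentre and one oxygen fewer than 17.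

**C3–isopropyl bond.** Dienol 15 is cut to ketone 13 and isopropylmagnesium chloride 14. The angular methyl shields the β face of the cyclopentanone, so the isopropyl group should enter from the α face and leave the hydroxyl β, as required. The forward reaction must add to a ketone whose C3a–H is both α-carbonyl and doubly allylic, which calls for an organocerium reagent.

**C8a–CH3 and C3a–H.** Ketone 13 is traced through enolate 12 to cyclopropyl ketone 11, then to cyclopropyl carbinol 10, allylic alcohol 9 and the achiral trienone 8. The shortest alternative is a copper-catalysed asymmetric conjugate methylation of 8 with AlMe3. That reaction is established for trisubstituted, β-substituted cyclic enones, whereas C3a=C8a of 8 is tetrasubstituted and ring-fused, so the plan does not rest on it. Instead an enantioselective ketone reduction creates a temporary C3 stereocentre. A hydroxyl-directed methylene transfer copies it onto C3a and C8a, oxidation removes it, and reductive opening of the cyclopropyl ketone turns the methylene into the angular methyl. This costs three extra steps but each is a standard reaction on a standard substrate class. The demand on the forward sequence is kinetic α-protonation of trienolate 12 from the face opposite the new methyl.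

**C3a–C8a and C3a–C4 (key disconnection).** Trienone 8 is cut to diazoketone 5 by way of norcaradiene 6 and cycloheptatrienone 7. Both rings and both skeletal bonds arise in one operation from a benzene ring, and the C6 methyl, the C6=C7 alkene, the C8 methylene and the C3 oxygen are all in place afterwards. Because the p-tolyl ring is symmetrical, only one regioisomer can form. Annulations that build the seven-membered ring from acyclic or cyclopentane precursors need more steps to reach the same substitution pattern (see below). The forward reaction must favour arene addition over carbenoid dimerisation and must be kept free of acid.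

**Diazoketone.** Compound 5 is cut at the acyl–diazomethyl bond to acid chloride 2 and (trimethylsilyl)diazomethane 3, via the C-silyl diazoketone 4, and 2 comes from commercial 3-(4-methylphenyl)propanoic acid 1. The starting acid already contains all but one of the carbons of trienone 8.

## Roads not taken

**Alternative 1:** a (4+3) annulation that cuts C5–C6 and C8–C8a.
- Forward step: Rh2(S-DOSP)4 or its enantiomer (divalent rhodium) would decompose methyl 2-diazobut-3-enoate A2 in the presence of the silyl dienol ether A1. Cyclopropanation of the siloxy alkene and Cope rearrangement of the cis-divinylcyclopropane would give the bicyclic enol ether A3.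
- Merits: the quaternary C8a is set catalytically in the same step that closes the seven-membered ring, and the route is convergent. In absolute stereocontrol this is better than the chosen plan, which needs a four-step relay.
- Weak points: the Cope step must form the quaternary carbon at a tetrasubstituted alkene terminus. A3 carries an ester on C6 that has to be taken down to a methyl without moving the alkene. Most seriously, A3 has no oxygen at C3: C1 to C3 are bare methylenes and C3 is β to the latent C4 carbonyl, so the tertiary carbinol would need a carbonyl transposition or a remote oxidation.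
- Comparison: the chosen plan delivers the C3 oxygen and the C6 methyl directly from the key step, and that outweighs the longer route to C8a.

**Alternative 2:** conjugate methylation with aldol cyclopentannulation, cutting C8a–CH3 and C3–C3a.
- Forward step: AlMe3 with Cu(OTf)2 (divalent copper) and a chiral phosphoramidite would add methyl to C8a of dienone A4. The aluminium enolate would close onto the side-chain isopropyl ketone, and acid would dehydrate the aldol to enone A5.
- Merits: the acceptor in A4 is a trisubstituted, β-substituted cycloheptenone, the class for which this conjugate addition is established. C8a would therefore come from one catalytic step, which is better than the relay used here.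
- Weak points: A4 is a skipped dienone with a methylene between carbonyl and alkene, prone to tautomerise into conjugation. The dehydration discards the very hydroxyl the target keeps. Restoring it means adding OH to C3 syn to the angular methyl and H to C3a anti to it across a tetrasubstituted enone, for example by nucleophilic epoxidation on the more hindered face followed by reductive opening. The C4 carbonyl still has to be reduced selectively.
- Comparison: the chosen plan sets C3 by addition anti to the angular methyl (the easy face), sets C3a by protonation, and sets C4 by hydroxyl direction, so each centre is set in the sense the substrate prefers.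

**Alternative 3:** a pinacol-type shift that makes C3a–C8a by migration.
- Forward step: buffered base treatment of the cis-fused decalin diol monomesylate A6 would let C8a migrate from C4 to C3a as the mesylate leaves. The cyclohexane contracts to the cyclopentane, the cyclohexene expands, and the trans-fused hydroxy ketone A7 results.
- Merits: the shift is stereospecific, so the trans ring fusion follows from the mesylate configuration, and A7 already holds the C3 carbinol and a C4 carbonyl. Only a directed reduction and an esterification would remain. At the ring fusion this is better than the chosen plan, which relies on a kinetic protonation.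
- Weak points: A6 needs four stereocentres, a tertiary ring-fusion carbinol next to a quaternary methyl carbon, and selective mesylation of the secondary hydroxyl between two tertiary ones. The C3 hydroxyl can intercept the leaving group as an epoxide, and A7 is a retro-aldol-prone β-hydroxy ketone. Building A6 would probably take longer than the whole of the present route.
- Comparison: the chosen plan reaches the bicyclic skeleton with correct substitution in three steps from an achiral aromatic acid, at the price of less certainty at C3a.

Key step: step 3

## Route

Step 1
Reactants: 1 3-(4-methylphenyl)propanoic acid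
Product: 2 3-(4-methylphenyl)propanoyl chloride
Conditions: (COCl)2 (1.3 equiv), DMF (cat.), CH2Cl2, 0 °C → rt; concentrate
Reagents that add atoms: oxalyl chloride, ClC(=O)C(=O)Cl
Why: Acid chloride formation through the Vilsmeier-type chloroiminium from DMF; nothing else in 1 reacts.

Step 2
Reactants: 2 3-(4-methylphenyl)propanoyl chloride; 3 (trimethylsilyl)diazomethane
Product: 5 1-diazo-4-(4-methylphenyl)butan-2-one, via C-silyl diazoketone 4 (not isolated)
Conditions: 3 (2.2 equiv), THF–MeCN (1:1), 0 °C → rt; aq NaHCO3 work-up
Reagents that add atoms: (trimethylsilyl)diazomethane (3), C[Si](C)(C)C=[N+]=[N-]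
Why: Acylation of the nucleophilic diazo carbon (Arndt–Eistert-type diazoketone synthesis); the second equivalent of 3 scavenges HCl so that no chloromethyl ketone forms, and 4 loses silicon on aqueous work-up.

Step 3
Reactants: 5 1-diazo-4-(4-methylphenyl)butan-2-one
Product: 8 6-methyl-3,4-dihydroazulen-1(2H)-one, via norcaradiene 6 (not isolated), via cycloheptatrienone 7 (not isolated)
Conditions: Rh2(OAc)4 (1 mol %), CH2Cl2, reflux, slow addition of 5 at high dilution; then Et3N, rt
Reagents that add atoms: none
Why: Rh2(OAc)4 (divalent rhodium) expels N2 from 5 to give an electrophilic carbenoid at C3a, which adds across the ipso–ortho π bond of the p-tolyl ring; this is the intramolecular Buchner reaction, the known cyclisation of 1-diazo-4-arylbutan-2-ones to dihydroazulenones. The [2+1] addition forms C3a–C8a and C3a–C4 and closes the five-membered ring by attack of the tethered carbenoid carbon on the ipso carbon. Norcaradiene 6 then opens by a thermally allowed disrotatory 6π electrocyclic reaction that breaks the former ipso–ortho bond C4–C8a, so the seven-membered ring arises by expansion of the benzene ring and gives 7. Et3N removes the acidic C3a–H and reprotonation at C8 gives the conjugated trienone 8, which has its ketone at C3 and alkenes at C3a=C8a, C4=C5 and C6=C7 in target numbering. No stereocentre remains, since the C3a centre of 6 and 7 is erased by the proton shift. Regiochemistry is not in question because the two ortho positions of the p-tolyl ring are equivalent, which places the methyl on C6. The selectivity needed is arene addition over carbenoid dimerisation, secured by slow addition at high dilution, and acid is excluded so that 6 does not collapse to the aromatic six-membered ketone.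

Step 4
Reactants: 8 6-methyl-3,4-dihydroazulen-1(2H)-one
Product: 9 (1S)-6-methyl-1,2,3,4-tetrahydroazulen-1-ol
Conditions: (R)-1-methyl-3,3-diphenyltetrahydro-1H,3H-pyrrolo[1,2-c][1,3,2]oxazaborole [(R)-Me-CBS] (15 mol %), catecholborane (1.5 equiv), toluene, −78 °C; MeOH then aq NaOH
Reagents that add atoms: none
Why: Corey–Bakshi–Shibata reduction: the oxazaborolidine binds the ketone with the tetrasubstituted alkenyl arm as the large group and delivers hydride to one face, which sets the carbinol (C3 of the target numbering) as S. The enone is locked s-trans and the reaction is run cold, so reduction stays 1,2 and the triene is untouched.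

Step 5
Reactants: 9 (1S)-6-methyl-1,2,3,4-tetrahydroazulen-1-ol
Product: 10 (3S,3aS,8aR)-6-methyl-1,2,3,8-tetrahydro-3a,8a-methanoazulen-3-ol
Conditions: Et2Zn (2.0 equiv), CH2I2 (2.0 equiv), CH2Cl2, −10 → 0 °C; aq NH4Cl
Reagents that add atoms: diiodomethane, ICI
Why: Simmons–Smith cyclopropanation (Furukawa variant): the zinc alkoxide delivers methylene to the allylic and most electron-rich alkene C3a=C8a from the hydroxyl face, so the C3 stereocentre fixes C3a and C8a. Limited carbenoid spares the homoallylic C4=C5.

Step 6
Reactants: 10 (3S,3aS,8aR)-6-methyl-1,2,3,8-tetrahydro-3a,8a-methanoazulen-3-ol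
Product: 11 (3aS,8aR)-6-methyl-1,2-dihydro-3a,8a-methanoazulen-3(8H)-one
Conditions: Dess–Martin periodinane (1.3 equiv), NaHCO3, CH2Cl2, 0 °C → rt
Reagents that add atoms: none
Why: Dess–Martin oxidation under bicarbonate buffer gives the ketone without acid that could open the vinylcyclopropane; the C3 stereocentre has served its purpose and chirality now resides in the cyclopropane.

Step 7
Reactants: 11 (3aS,8aR)-6-methyl-1,2-dihydro-3a,8a-methanoazulen-3(8H)-one
Product: 13 (3aR,8aR)-6,8a-dimethyl-1,2,8,8a-tetrahydroazulen-3(3aH)-one, via samarium trienolate 12 (not isolated)
Conditions: SmI2 (2.5 equiv), THF–HMPA, t-BuOH (2 equiv), −78 °C; then AcOH in THF, −78 °C; used at once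
Reagents that add atoms: none
Why: Reductive opening of a cyclopropyl ketone: the ketyl from SmI2 (divalent samarium) cleaves the cyclopropane bond that overlaps the carbonyl π system, the exocyclic C3a–CH2 bond and not the ring-fusion bond, so the methylene becomes the angular methyl with C8a unchanged. Trienolate 12 is then protonated kinetically at its α-carbon C3a, anti to the pseudoaxial angular methyl, which should give the trans fusion and leave the diene out of conjugation.

Step 8
Reactants: 13 (3aR,8aR)-6,8a-dimethyl-1,2,8,8a-tetrahydroazulen-3(3aH)-one; 14 isopropylmagnesium chloride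
Product: 15 (3R,3aR,8aR)-6,8a-dimethyl-3-(propan-2-yl)-1,2,3,3a,8,8a-hexahydroazulen-3-ol
Conditions: CeCl3 (anhydrous, 2 equiv) and 14 (2 equiv), THF, −78 °C, 1 h; then 13, −78 °C; aq NH4Cl
Reagents that add atoms: isopropylmagnesium chloride (14), CC(C)[Mg]Cl
Why: Organocerium 1,2-addition: the weakly basic, oxophilic cerium reagent adds to a ketone that a Grignard reagent would enolise or reduce. Attack is on the α face, opposite the angular methyl that shields the β face of the cyclopentanone, giving the 3β-hydroxyl (C3 R).

Step 9
Reactants: 15 (3R,3aR,8aR)-6,8a-dimethyl-3-(propan-2-yl)-1,2,3,3a,8,8a-hexahydroazulen-3-ol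
Product: 16 (3R,3aS,4S,5R,8aR)-4,5-epoxy-6,8a-dimethyl-3-(propan-2-yl)-1,2,3,3a,4,5,8,8a-octahydroazulen-3-ol
Conditions: VO(acac)2 (5 mol %), t-BuOOH (1.5 equiv, decane solution), 2,6-lutidine (0.2 equiv), CH2Cl2, 0 °C → rt
Reagents that add atoms: tert-butyl hydroperoxide, CC(C)(C)OO
Why: Hydroxyl-directed vanadium-catalysed epoxidation: the vanadate ester of the tertiary homoallylic alcohol delivers oxygen within the complex to C4=C5 on the hydroxyl (β) face and cannot reach the more electron-rich C6=C7. Lutidine buffers the acid-labile vinyl epoxide.

Step 10
Reactants: 16 (3R,3aS,4S,5R,8aR)-4,5-epoxy-6,8a-dimethyl-3-(propan-2-yl)-1,2,3,3a,4,5,8,8a-octahydroazulen-3-ol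
Product: 17 (3R,3aS,4R,8aR)-6,8a-dimethyl-3-(propan-2-yl)-1,2,3,3a,4,5,8,8a-octahydroazulene-3,4-diol
Conditions: Pd2(dba)3·CHCl3 (2.5 mol %), n-Bu3P (10 mol %), HCO2H/Et3N, 1,4-dioxane, rt
Reagents that add atoms: none
Why: Palladium-catalysed formate hydrogenolysis of an alkenyl oxirane: zerovalent palladium ionises the allylic C5–O bond anti to the epoxide to give a π-allylpalladium alkoxide over C5–C7. Hydride from the formate is transferred to C5, the terminus next to the carbinol, so C6=C7 and the C4 configuration are kept.

Step 11
Reactants: 17 (3R,3aS,4R,8aR)-6,8a-dimethyl-3-(propan-2-yl)-1,2,3,3a,4,5,8,8a-octahydroazulene-3,4-diol; 18 salicylic acid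
Product: 19 (3R,3aS,4S,8aR)-3-hydroxy-6,8a-dimethyl-3-(propan-2-yl)-1,2,3,3a,4,5,8,8a-octahydroazulen-4-yl 2-hydroxybenzoate
Conditions: 18 (2 equiv), PPh3 (2 equiv), DIAD (2 equiv), toluene, 0 °C → rt
Reagents that add atoms: salicylic acid (18), OC(=O)c1ccccc1O
Why: Mitsunobu esterification: the C4 alkoxyphosphonium is displaced by salicylate with inversion (4R to 4S). The carboxyl, far more acidic than the hydrogen-bonded phenol, is the nucleophile, its acidity suits a hindered alcohol, and the tertiary C3 hydroxyl is not activated.

## Compound list

1 | 3-(4-methylphenyl)propanoic acid | Cc1ccc(CCC(O)=O)cc1 | starting material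
2 | 3-(4-methylphenyl)propanoyl chloride | Cc1ccc(CCC(Cl)=O)cc1 | intermediate
3 | (trimethylsilyl)diazomethane | C[Si](C)(C)C=[N+]=[N-] | starting material
4 | 1-diazo-4-(4-methylphenyl)-1-(trimethylsilyl)butan-2-one | Cc1ccc(CCC(=O)C(=[N+]=[N-])[Si](C)(C)C)cc1 | intermediate (not isolated)
5 | 1-diazo-4-(4-methylphenyl)butan-2-one | Cc1ccc(CCC(=O)C=[N+]=[N-])cc1 | intermediate
6 | racemic norcaradiene: tricyclic ketone with a cyclopropane over C3a–C4–C8a, ketone at C3 and alkenes C5=C6 (methyl on C6) and C7=C8 | O=C1CCC23C=CC(C)=CC2C13 | intermediate (not isolated)
7 | racemic 6-methyl-3,8a-dihydroazulen-1(2H)-one (target numbering: C3 ketone, C3a–H, alkenes C4=C5, C6=C7, C8=C8a) | O=C1CCC2=CC=C(C)C=CC12 | intermediate (not isolated)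
8 | 6-methyl-3,4-dihydroazulen-1(2H)-one (target numbering: C3 ketone, alkenes C3a=C8a, C4=C5, C6=C7) | CC1=CCC2=C(C=C1)C(=O)CC2 | intermediate
9 | (1S)-6-methyl-1,2,3,4-tetrahydroazulen-1-ol (carbinol carbon is C3 of the target numbering) | CC1=CCC2=C(C=C1)[C@@H](O)CC2 | intermediate
10 | (3S,3aS,8aR)-6-methyl-1,2,3,8-tetrahydro-3a,8a-methanoazulen-3-ol (target numbering; cyclopropane methylene bridges C3a and C8a on the hydroxyl face) | O[C@H]1CC[C@@]23C[C@@]12C=CC(C)=CC3 | intermediate
11 | (3aS,8aR)-6-methyl-1,2-dihydro-3a,8a-methanoazulen-3(8H)-one (target numbering) | O=C1CC[C@@]23C[C@@]12C=CC(C)=CC3 | intermediate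
12 | diiodosamarium (trivalent samarium) (8aR)-6,8a-dimethyl-1,2,8,8a-tetrahydroazulen-3-olate | CC1=CC[C@@]2(C)CCC(O[Sm](I)I)=C2C=C1 | intermediate (not isolated)
13 | (3aR,8aR)-6,8a-dimethyl-1,2,8,8a-tetrahydroazulen-3(3aH)-one (target numbering; trans-fused) | CC1=CC[C@@]2(C)CCC(=O)[C@@H]2C=C1 | intermediate
14 | isopropylmagnesium chloride | CC(C)[Mg]Cl | starting material
15 | (3R,3aR,8aR)-6,8a-dimethyl-3-(propan-2-yl)-1,2,3,3a,8,8a-hexahydroazulen-3-ol | CC1=CC[C@@]2(C)CC[C@@](O)(C(C)C)[C@@H]2C=C1 | intermediate
16 | (3R,3aS,4S,5R,8aR)-4,5-epoxy-6,8a-dimethyl-3-(propan-2-yl)-1,2,3,3a,4,5,8,8a-octahydroazulen-3-ol (β-epoxide) | CC1=CC[C@@]2(C)CC[C@@](O)(C(C)C)[C@@H]2[C@@H]3O[C@@H]31 | intermediate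
17 | (3R,3aS,4R,8aR)-6,8a-dimethyl-3-(propan-2-yl)-1,2,3,3a,4,5,8,8a-octahydroazulene-3,4-diol (both hydroxyls β) | CC1=CC[C@@]2(C)CC[C@@](O)(C(C)C)[C@@H]2[C@H](O)C1 | intermediate
18 | salicylic acid | OC(=O)c1ccccc1O | starting material
19 | (3R,3aS,4S,8aR)-3-hydroxy-6,8a-dimethyl-3-(propan-2-yl)-1,2,3,3a,4,5,8,8a-octahydroazulen-4-yl 2-hydroxybenzoate (CNP0379621.1) | CC1=CC[C@@]2(C)CC[C@@](O)(C(C)C)[C@@H]2[C@@H](OC(=O)c2ccccc2O)C1 | target

## Step count and least certain steps

Total steps: 11. Longest linear sequence: 11 steps (1 to 19).

**Step 3 (key step).** The reaction type is well precedented on this substrate class. The most likely loss is carbenoid dimerisation if the addition is too fast, or acid-triggered collapse of the norcaradiene to the aromatic six-membered ketone (formal C–H insertion) before the proton shift is complete. The fallback sets out from 5 and returns at 8 with no new compound (F0). It gives up the one-pot rhodium cascade for two separately optimised operations on a different carbenoid. Cu(MeCN)4PF6 (monovalent copper) with a bis(oxazoline) ligand gives a less electrophilic carbenoid that is less prone to aromatic substitution. Compound 7 is then isolated on base-washed silica and isomerised to 8 in its own step with DBU.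

**Step 7.** Two processes can fail: electron transfer may open the wrong cyclopropane bond or touch the diene, and protonation of 12 may occur on the β face (cis fusion) or at C5 or C7 (conjugated isomers). The facial preference rests on the pseudoaxial angular methyl and is the least secure stereochemical assumption of the route. The fallback sets out from 11 and returns at 13, replacing electron transfer by a polar opening and separating the protonation from it.
- Me3SiI (from Me3SiCl and NaI, MeCN, Et3N, −40 °C) attacks the cyclopropane methylene and silylates oxygen to give (8aS)-8a-(iodomethyl)-6-methyl-3-(trimethylsilyloxy)-1,2,8,8a-tetrahydroazulene F1.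
- Radical deiodination (Bu3SnH, AIBN, benzene, 80 °C) gives (8aR)-6,8a-dimethyl-3-(trimethylsilyloxy)-1,2,8,8a-tetrahydroazulene F2, a purifiable form of enolate 12.
- Buffered desilylation (Bu4NF with AcOH, THF, −78 °C) delivers the C3a proton in a separate operation in which the proton donor can be varied freely, giving 13.

**Step 8.** The C3a–H of 13 is α to the ketone and doubly allylic, so deprotonation may compete with addition, and work-up would then scramble the ring fusion or move the alkenes. The fallback sets out from 13 and returns at 15 with no new compound (F0). It is a samarium Barbier reaction with 2-iodopropane (SmI2, THF–HMPA), in which the isopropyl group is delivered through ketyl and alkyl radical or organosamarium intermediates under essentially non-basic conditions.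

**Step 10 (and the vinyl epoxide made in step 9).** Hydride may be transferred to the wrong allyl terminus (C7), which would leave the alkene at C5=C6, and 16 may open under the Lewis-acidic or acidic media of steps 9 and 10. The fallback sets out from 15, bypasses 16 and returns at 17 through a tethered hydrosilylation and oxidation (Tamao–Ito sequence), which avoids both the epoxide and the π-allyl intermediate.
- Silylation with (HMe2Si)2NH gives (3R,3aR,8aR)-3-(dimethylsilyloxy)-6,8a-dimethyl-3-(propan-2-yl)-1,2,3,3a,8,8a-hexahydroazulene F3.
- Intramolecular hydrosilylation with Pt2[(CH2=CHSiMe2)2O]3 (zerovalent platinum) closes the tricyclic 2,2-dimethyl-1-oxa-2-silacyclopentane spanning C3–C3a–C4 F4, with silicon on the β face of C4 and hydrogen on C5.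
- Tamao–Fleming oxidation (H2O2, KF, KHCO3, THF–MeOH) replaces silicon by hydroxyl with retention to give 17.

**Step 11.** Activation of the hindered 4β-hydroxyl, flanked by the tertiary carbinol and the ring fusion, may be slow, and the alkoxyphosphonium may eliminate toward C5 to give a conjugated diene instead of being displaced. The fallback sets out from 17 and returns at 19, replacing inversion by substitution with an oxidation and directed reduction.
- Dess–Martin oxidation gives (3R,3aR,8aR)-3-hydroxy-6,8a-dimethyl-3-(propan-2-yl)-2,3,3a,5,8,8a-hexahydroazulen-4(1H)-one F5, the same structure as A7.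
- Me4NBH(OAc)3 (AcOH–MeCN, −30 °C; Evans–Saksena reduction) binds the C3 hydroxyl and delivers hydride internally to the β face of C4, giving (3R,3aS,4S,8aR)-6,8a-dimethyl-3-(propan-2-yl)-1,2,3,3a,4,5,8,8a-octahydroazulene-3,4-diol F6.
- The sodium alkoxide of F6 (NaN(SiMe3)2, THF, 0 °C) opens 2,2-dimethyl-4H-1,3-benzodioxin-4-one to give salicylate 19 directly, with loss of acetone and retention at C4.

## Further compounds

F0 | step 3 | none | none
F1 | step 7 | (8aS)-8a-(iodomethyl)-6-methyl-3-(trimethylsilyloxy)-1,2,8,8a-tetrahydroazulene | CC1=CC[C@@]2(CI)CCC(O[Si](C)(C)C)=C2C=C1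
F2 | step 7 | (8aR)-6,8a-dimethyl-3-(trimethylsilyloxy)-1,2,8,8a-tetrahydroazulene | CC1=CC[C@@]2(C)CCC(O[Si](C)(C)C)=C2C=C1
F0 | step 8 | none | none
F3 | step 10 | (3R,3aR,8aR)-3-(dimethylsilyloxy)-6,8a-dimethyl-3-(propan-2-yl)-1,2,3,3a,8,8a-hexahydroazulene | CC1=CC[C@@]2(C)CC[C@@](O[SiH](C)C)(C(C)C)[C@@H]2C=C1
F4 | step 10 | tricyclic 2,2-dimethyl-1-oxa-2-silacyclopentane spanning C3–C3a–C4 (silicon on the β face of C4) | CC1=CC[C@@]2(C)CC[C@]3(C(C)C)O[Si](C)(C)[C@@H]([C@H]23)C1
F5 | step 11 | (3R,3aR,8aR)-3-hydroxy-6,8a-dimethyl-3-(propan-2-yl)-2,3,3a,5,8,8a-hexahydroazulen-4(1H)-one | CC1=CC[C@@]2(C)CC[C@@](O)(C(C)C)[C@@H]2C(=O)C1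
F6 | step 11 | (3R,3aS,4S,8aR)-6,8a-dimethyl-3-(propan-2-yl)-1,2,3,3a,4,5,8,8a-octahydroazulene-3,4-diol | CC1=CC[C@@]2(C)CC[C@@](O)(C(C)C)[C@@H]2[C@@H](O)C1
A1 | alternative 1 | tert-butyldimethyl{[1-(2-methylcyclopent-1-en-1-yl)ethenyl]oxy}silane | C=C(O[Si](C)(C)C(C)(C)C)C1=C(C)CCC1
A2 | alternative 1 | methyl 2-diazobut-3-enoate | COC(=O)C(=[N+]=[N-])C=C
A3 | alternative 1 | methyl (8aR)-4-(tert-butyldimethylsilyloxy)-8a-methyl-1,2,3,5,8,8a-hexahydroazulene-6-carboxylate | COC(=O)C1=CC[C@@]2(C)CCCC2=C(O[Si](C)(C)C(C)(C)C)C1
A4 | alternative 2 | 6-methyl-3-(4-methyl-3-oxopentyl)cyclohepta-2,5-dien-1-one | CC1=CCC(CCC(=O)C(C)C)=CC(=O)C1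
A5 | alternative 2 | (8aR)-6,8a-dimethyl-3-(propan-2-yl)-1,2,8,8a-tetrahydroazulen-4(5H)-one | CC1=CC[C@@]2(C)CCC(C(C)C)=C2C(=O)C1
A6 | alternative 3 | cis-fused 2,8a-dihydroxy-4a,7-dimethyl-2-(propan-2-yl)-1,2,3,4,4a,5,8,8a-octahydronaphthalen-1-yl methanesulfonate (hydroxyls, mesylate and angular methyl on one face) | CC1=CC[C@@]2(C)CC[C@@](O)(C(C)C)[C@H](OS(C)(=O)=O)[C@@]2(O)C1
A7 | alternative 3 | (3R,3aR,8aR)-3-hydroxy-6,8a-dimethyl-3-(propan-2-yl)-2,3,3a,5,8,8a-hexahydroazulen-4(1H)-one (trans-fused) | CC1=CC[C@@]2(C)CC[C@@](O)(C(C)C)[C@@H]2C(=O)C1
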